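**Plan**

- Retrosynthesis: the three MOM ethers come off last. The 3-prenyl-4-pyranone is traced back by a 1,3-hydrogen shift (C2 to C1″) to a 3-(3-methylbut-2-enylidene)flavanone. This is cut at C3–C4, then at the O1–C2 aryl ether, then at the C2–alkyne bond.
- Enabling feature: in the pyranone ring, C4 is the formyl carbon of a salicylaldehyde and C3 is the proximal carbon of an enyne, held 1,6 to each other by the O1–C2 tether. The prenyl group on C3 is an isomer of the exocyclic dienylidene that alkyne hydroacylation leaves there.
- Forward: acetylide addition joins the B-ring aldehyde to the C5 enyne. A Mitsunobu etherification attaches the A-ring salicylaldehyde (O1–C2). The carbene-catalysed hydroacylation forms C3–C4 and closes the only new ring. Isomerisation and deprotection finish.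
- Stereochemistry: the target has no stereocentre and no stereogenic alkene. The racemic C2 centre and the E exocyclic alkene of the intermediates both vanish in the isomerisation.

Key step: step 7

Remark: since the target SMILES holds no stereogenic element, "single enantiomer" is read as the one achiral compound drawn; chiral intermediates are carried as racemates.

**Route**

Step 1
Reactants: 1 2,4-dihydroxybenzaldehyde
Product: 2 2,4-bis(methoxymethoxy)benzaldehyde
Conditions: MOMCl (2.5 equiv), K2CO3 (4 equiv), acetone, reflux
Reagents that add atoms: chloromethyl methyl ether, COCCl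
Why: Williamson-type O-alkylation (MOM protection); excess MOMCl and carbonate at reflux should etherify both the free 4-OH and the hydrogen-bonded 2-OH, and aryl MOM ethers withstand the organolithium, Mitsunobu, carbene and amine-base steps that follow.

Step 2
Reactants: 3 3-methylbut-2-enal
Product: 4 1,1-dibromo-4-methylpenta-1,3-diene
Conditions: CBr4, PPh3, Zn dust, CH2Cl2, rt (ylide pre-formed); then 3, 0 °C → rt
Reagents that add atoms: carbon tetrabromide, BrC(Br)(Br)Br
Why: Corey–Fuchs dibromo-olefination; the dibromomethylene ylide should add 1,2 to the enal in a Wittig reaction and leave the trisubstituted alkene untouched.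

Step 3
Reactants: 4 1,1-dibromo-4-methylpenta-1,3-diene; 2 2,4-bis(methoxymethoxy)benzaldehyde
Product: 6 (±)-1-[2,4-bis(methoxymethoxy)phenyl]-5-methylhex-4-en-2-yn-1-ol, via lithium 4-methylpent-3-en-1-yn-1-ide 5 (not isolated)
Conditions: 4, n-BuLi (2.1 equiv per 4), THF, −78 → 0 °C; then 2, −78 °C → rt; sat. aq. NH4Cl
Reagents that add atoms: none
Why: Second stage of the Corey–Fuchs sequence with in-flask trapping; bromine–lithium exchange, Fritsch–Buttenberg–Wiechell rearrangement and deprotonation should give the lithium acetylide, which adds 1,2 to aldehyde 2 without the volatile enyne being handled, and the carbinol centre may form racemic because this carbon (later C2) ends sp2.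

Step 4
Reactants: 7 2,4,6-trihydroxybenzaldehyde
Product: 8 2,6-dihydroxy-4-methoxybenzaldehyde
Conditions: MeI (1.0 equiv), K2CO3 (1.0 equiv), acetone, rt
Reagents that add atoms: iodomethane, CI
Why: Regioselective Williamson methylation; the 4-OH is para to the formyl group, is the only hydroxyl not ortho to it and free of chelation, and is the most acidic, so one equivalent each of base and iodomethane should methylate it alone.

Step 5
Reactants: 8 2,6-dihydroxy-4-methoxybenzaldehyde
Product: 9 2-hydroxy-4-methoxy-6-(methoxymethoxy)benzaldehyde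
Conditions: MOMCl (1.05 equiv), K2CO3 (1.5 equiv), acetone, 0 °C → rt
Reagents that add atoms: chloromethyl methyl ether, COCCl
Why: Mono-protection of a symmetrical diol; either hydroxyl gives the same product, and after the first etherification the remaining hydroxyl is locked in a hydrogen bond to the formyl oxygen and deactivated, so the reaction should stop at the mono-MOM ether.

Step 6
Reactants: 6 (±)-1-[2,4-bis(methoxymethoxy)phenyl]-5-methylhex-4-en-2-yn-1-ol; 9 2-hydroxy-4-methoxy-6-(methoxymethoxy)benzaldehyde
Product: 10 (±)-2-{[1-(2,4-bis(methoxymethoxy)phenyl)-5-methylhex-4-en-2-yn-1-yl]oxy}-4-methoxy-6-(methoxymethoxy)benzaldehyde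
Conditions: PPh3 (1.5 equiv), DIAD (1.5 equiv), THF, 0 °C → rt
Reagents that add atoms: none
Why: Mitsunobu etherification; the salicylaldehyde-type phenol is acidic enough to protonate the betaine, and its phenoxide should displace the alkoxyphosphonium of the secondary benzylic/propargylic alcohol under neutral conditions that spare the aldehyde, enyne and MOM groups, inversion being immaterial at a racemic centre.

Step 7
Reactants: 10 (±)-2-{[1-(2,4-bis(methoxymethoxy)phenyl)-5-methylhex-4-en-2-yn-1-yl]oxy}-4-methoxy-6-(methoxymethoxy)benzaldehyde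
Product: 11 (±)-(E)-2-[2,4-bis(methoxymethoxy)phenyl]-7-methoxy-5-(methoxymethoxy)-3-(3-methylbut-2-en-1-ylidene)chroman-4-one
Conditions: 3-mesityl-5,6,7,8-tetrahydro-4H-cyclohepta[d]thiazol-3-ium perchlorate (10 mol %), K2CO3 (20 mol %), THF (0.05 M), 70 °C
Reagents that add atoms: none
Why: The thiazolylidene freed by K2CO3 adds to the formyl group to give the Breslow intermediate, an acyl anion equivalent; its nucleophilic carbon attacks the proximal alkyne carbon while its O–H proton passes to the distal one in a concerted Conia-ene-type transition state, after which the carbene is expelled. The closest known reaction is the carbene-catalysed intramolecular hydroacylation of unactivated internal alkynes in 2-(propargyloxy)benzaldehydes to 3-alkylidenechroman-4-ones. The dihydropyranone ring closes in the 6-exo-dig mode, the 7-endo alternative being disfavoured by the short O–CH tether. No new stereocentre arises (C2 stays racemic), and the syn delivery of acyl carbon and hydrogen fixes the E geometry of the exocyclic alkene. The step needs the intramolecular hydroacylation to outrun benzoin dimerisation and base-induced propargyl-to-allene isomerisation; the two ortho substituents flanking the formyl group block the bimolecular benzoin, the tether holds the alkyne next to the Breslow carbon, a thiazolylidene with a single N-aryl group can still reach the hindered aldehyde, and only catalytic carbonate is present as base.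

Step 8
Reactants: 11 (±)-(E)-2-[2,4-bis(methoxymethoxy)phenyl]-7-methoxy-5-(methoxymethoxy)-3-(3-methylbut-2-en-1-ylidene)chroman-4-one
Product: 12 2-[2,4-bis(methoxymethoxy)phenyl]-7-methoxy-5-(methoxymethoxy)-3-(3-methylbut-2-en-1-yl)-4H-chromen-4-one
Conditions: DBU (0.5 equiv), toluene, 80 °C, stopped when 11 is consumed
Reagents that add atoms: none
Why: Base-mediated exo-to-endo prototropic isomerisation (formal 1,3-hydrogen shift), the known behaviour of 3-alkylidene- and 3-arylideneflavanones; DBU should remove the C2 hydrogen (benzylic, α to oxygen, allylic to the dienone) and reprotonation of the delocalised anion at C1″ gives the 3-prenyl-4-pyranone, whose aromatic stabilisation makes the shift irreversible under these conditions and erases the C2 centre.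

Step 9
Reactants: 12 2-[2,4-bis(methoxymethoxy)phenyl]-7-methoxy-5-(methoxymethoxy)-3-(3-methylbut-2-en-1-yl)-4H-chromen-4-one
Product: 13 2-(2,4-dihydroxyphenyl)-5-hydroxy-7-methoxy-3-(3-methylbut-2-en-1-yl)-4H-chromen-4-one
Conditions: HCl in MeOH (1.25 M), 0 → 40 °C, monitored
Reagents that add atoms: none
Why: Acid-catalysed acetal exchange with methanol (MOM removal); dilute anhydrous methanolic HCl should cleave all three aryl MOM ethers, the chelated 5-O-MOM first, while the prenyl alkene, which is not placed for an easy chromane-type cyclisation onto a phenol, should survive the short mild exposure.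

**Compound list**

1 | 2,4-dihydroxybenzaldehyde | O=Cc1ccc(O)cc1O | starting material
2 | 2,4-bis(methoxymethoxy)benzaldehyde | COCOc1ccc(C=O)c(OCOC)c1 | intermediate
3 | 3-methylbut-2-enal | CC(C)=CC=O | starting material
4 | 1,1-dibromo-4-methylpenta-1,3-diene | CC(C)=CC=C(Br)Br | intermediate
5 | lithium 4-methylpent-3-en-1-yn-1-ide (not isolated) | [Li]C#CC=C(C)C | intermediate
6 | (±)-1-[2,4-bis(methoxymethoxy)phenyl]-5-methylhex-4-en-2-yn-1-ol | COCOc1ccc(C(O)C#CC=C(C)C)c(OCOC)c1 | intermediate
7 | 2,4,6-trihydroxybenzaldehyde | O=Cc1c(O)cc(O)cc1O | starting material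
8 | 2,6-dihydroxy-4-methoxybenzaldehyde | COc1cc(O)c(C=O)c(O)c1 | intermediate
9 | 2-hydroxy-4-methoxy-6-(methoxymethoxy)benzaldehyde | COCOc1cc(OC)cc(O)c1C=O | intermediate
10 | (±)-2-{[1-(2,4-bis(methoxymethoxy)phenyl)-5-methylhex-4-en-2-yn-1-yl]oxy}-4-methoxy-6-(methoxymethoxy)benzaldehyde | COCOc1ccc(C(Oc2cc(OC)cc(OCOC)c2C=O)C#CC=C(C)C)c(OCOC)c1 | intermediate
11 | (±)-(E)-2-[2,4-bis(methoxymethoxy)phenyl]-7-methoxy-5-(methoxymethoxy)-3-(3-methylbut-2-en-1-ylidene)chroman-4-one | COCOc1ccc(C2Oc3cc(OC)cc(OCOC)c3C(=O)/C2=C/C=C(C)C)c(OCOC)c1 | intermediate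
12 | 2-[2,4-bis(methoxymethoxy)phenyl]-7-methoxy-5-(methoxymethoxy)-3-(3-methylbut-2-en-1-yl)-4H-chromen-4-one | COCOc1ccc(-c2oc3cc(OC)cc(OCOC)c3c(=O)c2CC=C(C)C)c(OCOC)c1 | intermediate
13 | 2-(2,4-dihydroxyphenyl)-5-hydroxy-7-methoxy-3-(3-methylbut-2-en-1-yl)-4H-chromen-4-one | COc1cc(O)c2c(=O)c(CC=C(C)C)c(-c3ccc(O)cc3O)oc2c1 | target

**Totals**

Total step count: 9. Longest linear sequence: 6 steps (for example 1 → 2 → 6 → 10 → 11 → 12 → 13).

**Steps most likely to fail**

1. Step 7. Carbene addition to the doubly ortho-substituted, electron-rich aldehyde may be too slow, so that the substrate stays unchanged or drifts into base-induced propargyl-to-allene isomerisation.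
Fallback: it sets out from 10 and makes the same C3–C4 bond by a nickel(0)-catalysed reductive ynal cyclisation (Ni(cod)2, PBu3, Et3SiH, THF). Oxidative cyclisation in the 6-exo mode bonds the aldehyde carbon to the alkyne carbon remote from the alkene, the innate preference of conjugated enynes, and should give (E)-2-[2,4-bis(methoxymethoxy)phenyl]-7-methoxy-5-(methoxymethoxy)-3-(3-methylbut-2-en-1-ylidene)-4-(triethylsilyloxy)chromane F1 as a diastereomer mixture. TBAF in THF then frees (Z)-2-[2,4-bis(methoxymethoxy)phenyl]-7-methoxy-5-(methoxymethoxy)-3-(3-methylbut-2-en-1-ylidene)chroman-4-ol F2, which has the same alkene geometry (the descriptor changes only through CIP priorities). MnO2 in CH2Cl2 oxidises this allylic alcohol to 11, where the route is rejoined.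

2. Step 8. The base may deprotonate the terminal methyl groups of the dienone instead of C2, or the delocalised anion may be reprotonated at C3″, so that the double bonds move into the side chain rather than leaving a prenyl group. Prolonged heating may also pull the prenyl alkene into conjugation with the pyranone.
Fallback: it sets out from 11 and replaces the hydrogen shift by a reduction–dehydrogenation pair. Catecholborane (THF, −20 °C → rt, then aqueous work-up) reduces the s-cis exocyclic enone in the 1,4 sense through a cyclic transition state and should give (±)-2-[2,4-bis(methoxymethoxy)phenyl]-7-methoxy-5-(methoxymethoxy)-3-(3-methylbut-2-en-1-yl)chroman-4-one F3. DDQ in dioxane at 80 °C then abstracts hydride from C2 (benzylic, α to oxygen, on an electron-rich aryl) and a proton leaves C3, giving 12, where the route is rejoined.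

3. Step 6. The activated alkoxyphosphonium may ionise to a delocalised benzylic/propargylic cation that is captured at the wrong terminus (allenyl ether), at a ring carbon of the phenol, or by the hydrazide anion.
Fallback: it sets out from 2 and builds the ether before the enyne. Ethynylmagnesium bromide (THF, 0 °C) gives (±)-1-[2,4-bis(methoxymethoxy)phenyl]prop-2-yn-1-ol F4, and Ac2O, Et3N and DMAP give (±)-1-[2,4-bis(methoxymethoxy)phenyl]prop-2-yn-1-yl acetate F5. Copper-catalysed propargylic etherification with phenol 9 (CuOTf, pybox ligand, i-Pr2NEt) runs through a copper allenylidene that is attacked only at the carbinol carbon and should give (±)-2-{[1-(2,4-bis(methoxymethoxy)phenyl)prop-2-yn-1-yl]oxy}-4-methoxy-6-(methoxymethoxy)benzaldehyde F6. Sonogashira coupling with 1-bromo-2-methylprop-1-ene (PdCl2(PPh3)2, CuI, Et3N, 50 °C) then gives 10, where the route is rejoined.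

**Further compounds**

F1 | step 7 | (E)-2-[2,4-bis(methoxymethoxy)phenyl]-7-methoxy-5-(methoxymethoxy)-3-(3-methylbut-2-en-1-ylidene)-4-(triethylsilyloxy)chromane (racemic, diastereomer mixture) | COCOc1ccc(C2Oc3cc(OC)cc(OCOC)c3C(O[Si](CC)(CC)CC)/C2=C/C=C(C)C)c(OCOC)c1
F2 | step 7 | (Z)-2-[2,4-bis(methoxymethoxy)phenyl]-7-methoxy-5-(methoxymethoxy)-3-(3-methylbut-2-en-1-ylidene)chroman-4-ol (racemic, diastereomer mixture) | COCOc1ccc(C2Oc3cc(OC)cc(OCOC)c3C(O)/C2=C/C=C(C)C)c(OCOC)c1
F3 | step 8 | (±)-2-[2,4-bis(methoxymethoxy)phenyl]-7-methoxy-5-(methoxymethoxy)-3-(3-methylbut-2-en-1-yl)chroman-4-one (cis/trans mixture) | COCOc1ccc(C2Oc3cc(OC)cc(OCOC)c3C(=O)C2CC=C(C)C)c(OCOC)c1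
F4 | step 6 | (±)-1-[2,4-bis(methoxymethoxy)phenyl]prop-2-yn-1-ol | COCOc1ccc(C(O)C#C)c(OCOC)c1
F5 | step 6 | (±)-1-[2,4-bis(methoxymethoxy)phenyl]prop-2-yn-1-yl acetate | COCOc1ccc(C(OC(C)=O)C#C)c(OCOC)c1
F6 | step 6 | (±)-2-{[1-(2,4-bis(methoxymethoxy)phenyl)prop-2-yn-1-yl]oxy}-4-methoxy-6-(methoxymethoxy)benzaldehyde | COCOc1ccc(C(Oc2cc(OC)cc(OCOC)c2C=O)C#C)c(OCOC)c1
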